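I start with the easy step: I track the fraction left, not the fraction made, so each reading becomes one subtraction.

| flask | substrate | coupling partner | free catalyst | impurity | remark | time |
|---|---|---|---|---|---|---|
| violet | 0.050 M | 0.060 M | 50 µM | 14 µM | run made earlier |  |
| green | 0.050 M | 0.084 M | 50 µM | 14 µM | run made earlier |  |
| grey | 0.050 M | 0.13 M | 50 µM | 14 µM | run made earlier |  |
| alder | 0.050 M (fed, over 50 h) | 0.0600 M | 50 µM | 14 µM | all else is in the flask from the start; the feed brings no volume worth counting | 2.5 d |
| larch | 0.050 M | 0.0600 M (fed, over 50 h) | 50 µM | 14 µM | all else is in the flask from the start; the feed brings no volume worth counting | 2.5 d |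
| oak | 0.050 M | 0.0600 M (in portions, 3, over 50 h) | 50 µM | 14 µM | first portion at the start, last at 50 h | 2.5 d |
| ash | 0.050 M | 0.0600 M | 50 µM | 14 µM | everything together at the start | 2.5 d |
| birch | 0.050 M | 0.0600 M (fed, over 12 h) | 50 µM | 14 µM | all else is in the flask from the start; the feed brings no volume worth counting | 2.5 d |

violet run (percent of the substrate charged): time / h: target / % = 3.00: 33; 6.00: 62; 15.0: 78; 40.0: 90

green run (percent of the substrate charged): time / d: target / % = 0.208: 55; 0.500: 77; 1.04: 85; 2.50: 97

grey run (percent of the substrate charged): time / d: target / % = 0.625: 80; 1.25: 85; 2.08: 93; 2.50: 96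

(readings scatter by 1.5 percentage points)

* the flask with the highest amount of target, in percent of the substrate charged ("all alike" if they lie within 1.5 percentage points) (alder / larch / oak / ash / birch / all alike)
* final target, as a percentage of the substrate charged, in alder
* final target, as a percentage of the substrate charged, in larch
* final target, as a percentage of the substrate charged, in oak
* final target, as a percentage of the substrate charged, in ash
* final target, as a percentage of the substrate charged, in birch



1. Violet has made 33% after 3.00 h, a fast rate of 0.110 h⁻¹ of the charge. Green, with more coupling partner, reads 0.110 h⁻¹, so within the scatter of these readings the partner does not move this rate. I call the inverse the burn time, the time the fast stretch needs for the whole charge: 9.09 h.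

2. Violet still has 22.0% left after 15.0 h and 10.0% after 40.0 h. I read this as a first-order tail. Its remainder half-life, the time in which the fraction left halves once the fast stretch is over, is 22.0 h, a reading that carries the scatter.

3. These two times stand at a ratio of 2.42, so what enters the remainder returns more slowly than free substrate burns. My assumption is that the remainder forms from substrate standing free.

4. Ash repeats violet and runs on, so I reckon 5.32% left. In larch the partner arrives on average 25.0 h late, which gives 11.7% left. Alder's substrate arrives over 5.50 burn times, so little stands free, and I put alder above ash.

5. The forecast differs: it puts ash first, with alder at 85%, larch at 87%, oak at 84%, ash at 96% and birch at 95.5%, reading “this sharp stop looks like a turnover-counted death”.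

6. The flasks give alder as highest: alder 98.9%, larch 87.1%, oak 85.5%, ash 95.2%, birch 94.2%.

    coupling partner + catalyst intermediate B → catalyst intermediate C (k = 1.60 × 10⁵ L mol⁻¹ h⁻¹)
    free catalyst + impurity → spent catalyst (k = 2.10 × 10⁶ L mol⁻¹ h⁻¹)
    catalyst intermediate D → free catalyst + target (k = 1800 h⁻¹)
    catalyst intermediate A → catalyst intermediate B (k = 190 h⁻¹)
    substrate + free catalyst → catalyst intermediate A (k = 1.20 × 10⁵ L mol⁻¹ h⁻¹)
    substrate ⇌ dormant form (K = 3.20, k = 0.110 h⁻¹)
    catalyst intermediate C → by-product + catalyst intermediate D (k = 1100 h⁻¹)

At 2.50 d the dormant form stands at 1.07% in alder, 4.79% in ash and 12.8% in larch, close to what each flask lacks of full target. Counted in halvings of the dormant form, alder stands 2.16 ahead of ash and larch 1.42 behind it, which at my remainder half-life of 22.0 h, a reading with its scatter, comes to about 47.6 h and 31.2 h.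

The numbers in the tables were generated by integration on assumed constants.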